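**Retrosynthetic overview**
- Target 29 ← cleavage of four aryl methyl ethers ← fourfold formylation of the four free arene positions of chroman 27.
- Chroman 27 ← tethered vinylketene–ynol ether benzannulation of cyclobutenone 22: the pyran ring closes first ([2+2], C4a–C8a and C7–C8), ring A second (ring opening, six-electron closure at C6–C7); ring B is carried from the start.
- Feature used: the C4a–C8a bond shared by ring A and the pyran ring, with ring A oxygenated at C8a (O1), C5 and C7, the 1,3,5-pattern that a 3-alkoxyvinylketene and an alkynyl ether deliver.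
- Precursor 22 ← ketene/siloxyalkyne [2+2] on diyne 19, then removal of both silyl groups and O-methylation ← O-ethynylation and acetylide oxidation of hydroxy alkyne 14 ← lactone 12.
- Lactone 12 (C2, C3, C4 set on a butyrolactone template) ← butenolide 5 by anti cuprate addition/aldol, dehydration, cis-selective hydrogenation ← asymmetric propiolate addition to aldehyde 1.

Key step: step 11

Remarks on the chemistry:
- Assumption: the ligand antipode in step 1 is the one that gives the (R)-carbinol; if the facial sense is opposite, the other ligand enantiomer is used.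
- The ethynyl ether is made before the cyclobutenone and carried as its C-triisopropylsilyl derivative. A free alkoxide or n-BuLi would attack a 3-alkoxycyclobutenone, and a free ynol ether would consume ketene. Both silyl groups are removed together just before the key step.
- Ketene is generated on site by pyrolysis of acetone and used as a gas stream.

**Step 1**
Reactants: 1 2,4,6-trimethoxybenzaldehyde; 2 methyl propiolate
Product: 3 methyl (R)-4-hydroxy-4-(2,4,6-trimethoxyphenyl)but-2-ynoate
Conditions: Me2Zn (3 eq), (R,R)-ProPhenol (10 mol %), Ph3PO (20 mol %), toluene, 4 °C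
Reagents that add atoms: none
Why: Dinuclear zinc–ProPhenol asymmetric alkynylation of an aryl aldehyde with a propiolate, in which the chiral zinc alkoxide pocket differentiates the aldehyde faces and sets the carbinol centre (future C2) as R.

**Step 2**
Reactants: 3 methyl (R)-4-hydroxy-4-(2,4,6-trimethoxyphenyl)but-2-ynoate
Product: 5 (R)-5-(2,4,6-trimethoxyphenyl)furan-2(5H)-one, via Z-hydroxy enoate 4 (not isolated)
Conditions: H2 (1 atm), Pd/CaCO3–Pb(OAc)2 (Lindlar), quinoline, EtOAc, rt; then PPTS (5 mol %), CH2Cl2, rt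
Reagents that add atoms: none
Why: Lindlar semihydrogenation gives the Z-enoate, whose hydroxyl is held next to the ester and lactonises to the butenolide without touching the carbinol centre.

**Step 3**
Reactants: 5 (R)-5-(2,4,6-trimethoxyphenyl)furan-2(5H)-one; 6 isopropylmagnesium chloride; 7 isobutyraldehyde
Product: 9 (3S,4R,5R)-3-(1-hydroxy-2-methylpropyl)-4-(propan-2-yl)-5-(2,4,6-trimethoxyphenyl)oxolan-2-one (both carbinol epimers), via magnesium enolate 8 (not isolated)
Conditions: 6 (2.4 eq), CuBr·SMe2 (1.2 eq), THF, −78 °C; then 7, −78 → −40 °C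
Reagents that add atoms: none
Why: Cuprate conjugate addition to the butenolide anti to the C5 aryl group sets the isopropyl centre (future C3) trans to the aryl group, and the enolate is trapped by aldol addition anti to the new isopropyl group (three-component coupling), the carbinol centre being removed in step 4.

**Step 4**
Reactants: 9 (3S,4R,5R)-3-(1-hydroxy-2-methylpropyl)-4-(propan-2-yl)-5-(2,4,6-trimethoxyphenyl)oxolan-2-one
Product: 11 (4R,5R,E)-3-(2-methylpropylidene)-4-(propan-2-yl)-5-(2,4,6-trimethoxyphenyl)oxolan-2-one, via mesylate 10 (not isolated)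
Conditions: MsCl, Et3N, CH2Cl2, 0 °C; then DBU, rt
Reagents that add atoms: none
Why: Mesylation followed by E1cB elimination through the lactone enolate completes an aldol condensation and creates no stereocentre.

**Step 5**
Reactants: 11 (4R,5R,E)-3-(2-methylpropylidene)-4-(propan-2-yl)-5-(2,4,6-trimethoxyphenyl)oxolan-2-one
Product: 12 (3S,4R,5R)-3-(2-methylpropyl)-4-(propan-2-yl)-5-(2,4,6-trimethoxyphenyl)oxolan-2-one
Conditions: H2 (1 atm), Rh/Al2O3 (5 wt %), EtOAc, rt
Reagents that add atoms: none
Why: Heterogeneous hydrogenation of the exocyclic alkene from the face opposite the adjacent isopropyl group places the isobutyl group cis to it (future C4, S), and Rh/Al2O3 is chosen over Pd/C to avoid hydrogenolysis of the benzylic lactone C–O bond.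

**Step 6**
Reactants: 12 (3S,4R,5R)-3-(2-methylpropyl)-4-(propan-2-yl)-5-(2,4,6-trimethoxyphenyl)oxolan-2-one
Product: 13 (3S,4R,5R)-3-(2-methylpropyl)-4-(propan-2-yl)-5-(2,4,6-trimethoxyphenyl)oxolan-2-ol (both anomers)
Conditions: i-Bu2AlH (1.1 eq), CH2Cl2, −78 °C
Reagents that add atoms: none
Why: Partial hydride reduction of a lactone stops at the lactol because the aluminium hemiacetal is stable at low temperature.

**Step 7**
Reactants: 13 (3S,4R,5R)-3-(2-methylpropyl)-4-(propan-2-yl)-5-(2,4,6-trimethoxyphenyl)oxolan-2-ol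
Product: 14 (1R,2R,3S)-3-ethynyl-5-methyl-2-(propan-2-yl)-1-(2,4,6-trimethoxyphenyl)hexan-1-ol
Conditions: dimethyl (1-diazo-2-oxopropyl)phosphonate, K2CO3, MeOH, 0 °C → rt
Reagents that add atoms: dimethyl (1-diazo-2-oxopropyl)phosphonate, CC(=O)C(=[N+]=[N-])P(=O)(OC)OC
Why: Seyferth–Gilbert homologation (Ohira–Bestmann reagent) of the open hydroxy aldehyde form of the lactol turns the aldehyde carbon (future C4a) into the inner alkyne carbon, and the mild carbonate base is expected to leave the adjacent stereocentre intact.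

**Step 8**
Reactants: 14 (1R,2R,3S)-3-ethynyl-5-methyl-2-(propan-2-yl)-1-(2,4,6-trimethoxyphenyl)hexan-1-ol
Product: 16 (1R,2R,3S)-5-methyl-2-(propan-2-yl)-3-({[tri(propan-2-yl)silyl]oxy}ethynyl)-1-(2,4,6-trimethoxyphenyl)hexan-1-ol, via dilithium ynolate alkoxide 15 (not isolated)
Conditions: LiN(SiMe3)2 (2.2 eq), THF, −78 °C; t-BuOOLi (from t-BuOOH and LiN(SiMe3)2, 1.2 eq), −78 → 0 °C; i-Pr3SiCl (1.2 eq), −78 → 0 °C
Reagents that add atoms: tert-butyl hydroperoxide, CC(C)(C)OO; chlorotri(propan-2-yl)silane, CC(C)[Si](Cl)(C(C)C)C(C)C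
Why: Oxidation of the lithium acetylide by lithium tert-butyl peroxide gives the ynolate, which the bulky silyl chloride should silylate on oxygen faster than it silylates the hindered secondary lithium alkoxide, so that the carbinol returns free on work-up (ynolate formation and O-silylation to a siloxyalkyne).

**Step 9**
Reactants: 16 (1R,2R,3S)-5-methyl-2-(propan-2-yl)-3-({[tri(propan-2-yl)silyl]oxy}ethynyl)-1-(2,4,6-trimethoxyphenyl)hexan-1-ol
Product: 19 (1R,2R,3S)-diyne in which the carbinol oxygen of 16 carries a [tri(propan-2-yl)silyl]ethynyl group, via dichlorovinyl ether 17 (not isolated), via lithium alkoxyacetylide 18 (not isolated)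
Conditions: KH (1.5 eq), THF, 0 °C; Cl2C=CHCl (1.1 eq), −50 °C → rt; n-BuLi (2.5 eq), −78 → −40 °C; i-Pr3SiOTf (1.3 eq), −78 → 0 °C
Reagents that add atoms: trichloroethylene, ClC=C(Cl)Cl; tri(propan-2-yl)silyl trifluoromethanesulfonate, CC(C)[Si](OS(=O)(=O)C(F)(F)F)(C(C)C)C(C)C
Why: Ynol ether synthesis by addition of the potassium alkoxide to dichloroacetylene formed in situ, elimination and chlorine–lithium exchange with n-BuLi, and C-silylation of the lithium alkoxyacetylide, with retention at the carbinol carbon because only the O–H bond reacts and with any ynolate released from the siloxyalkyne re-silylated by the same triflate.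

**Step 10**
Reactants: 19 (1R,2R,3S)-diyne with siloxyalkyne and C-silylated ethynyl ether
Product: 22 2-[(1R,2R,3S)-1-(ethynyloxy)-5-methyl-2-(propan-2-yl)-1-(2,4,6-trimethoxyphenyl)hexan-3-yl]-3-methoxycyclobut-2-en-1-one, via bis-silyl cyclobutenone 20 (not isolated), via cyclobutenolate 21 (not isolated)
Conditions: ketene (excess), CH2Cl2, 0 °C; purge, switch to THF; Bu4NF (2.5 eq), −20 → 0 °C; Me2SO4 (3 eq), 0 °C → rt; chromatography on neutral alumina, cold
Reagents that add atoms: ketene, C=C=O; dimethyl sulfate, COS(=O)(=O)OC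
Why: The [2+2] cycloaddition of ketene with a siloxyalkyne gives the 3-siloxycyclobutenone regioselectively (ketene carbonyl carbon to the alkyl-bearing alkyne carbon) while the ynol ether is shielded at its nucleophilic carbon by the triisopropylsilyl group, after which fluoride removes both silyl groups and the ambident cyclobutenolate is O-methylated by the hard electrophile, C-methylation at the hindered ring carbon being disfavoured.

**Step 11**
Reactants: 22 2-[(1R,2R,3S)-1-(ethynyloxy)-5-methyl-2-(propan-2-yl)-1-(2,4,6-trimethoxyphenyl)hexan-3-yl]-3-methoxycyclobut-2-en-1-one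
Product: 27 (2R,3R,4S)-5-methoxy-4-(2-methylpropyl)-3-(propan-2-yl)-2-(2,4,6-trimethoxyphenyl)-3,4-dihydro-2H-chromen-7-ol, via vinylketene 23 (not isolated), via fused cyclobutenone 24 (not isolated), via dienylketene 25 (not isolated), via cyclohexadienone 26 (not isolated)
Conditions: hν (300 nm, Pyrex), degassed toluene (0.005 M), 15 °C; then 80 °C
Reagents that add atoms: none
Why: Proposed new method: n→π* excitation opens the 3-methoxycyclobutenone by four-electron electrocyclic cleavage to the 3-methoxyvinylketene 23, and its ketene unit undergoes [2+2] cycloaddition with the tethered ethynyl ether (ketene carbon to the alkyne CH, forming C7–C8; α-carbon to the oxygen-bearing alkyne carbon, forming C4a–C8a), which closes the pyran ring as a six-membered ring fused to the new cyclobutenone 24. Four-electron opening of 24 gives dienylketene 25, and six-electron electrocyclisation (C6–C7) followed by tautomerisation of dienone 26 closes ring A as the C7 phenol with the C5 methoxy group in place. The closest known reaction is the intermolecular Danheiser benzannulation of cyclobutenones with alkoxy- and siloxyalkynes, including its photochemical variant, together with intramolecular ketene–alkene [2+2] cycloadditions through four-atom tethers; a version tethered through the ynol ether oxygen that closes a chroman has not been described. No stereocentre is formed, and C2, C3 and C4 are not touched under these neutral, acid-free conditions. The regiochemistry the step needs is secured twice, by the polarity of the ynol ether and by the four-atom tether C4–C3–C2–O1, and in 25 the endocyclic C4a=C8a double bond holds the methoxyvinyl group cis to the ketene arm so that the six-electron closure is geometrically assured. Irradiation at ambient temperature is chosen because the secondary benzylic ethynyl ether would lose ketene by retro-ene fragmentation on heating, and warming is applied only after the ynol ether has been consumed.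

**Step 12**
Reactants: 27 (2R,3R,4S)-5-methoxy-4-(2-methylpropyl)-3-(propan-2-yl)-2-(2,4,6-trimethoxyphenyl)-3,4-dihydro-2H-chromen-7-ol
Product: 28 (2R,3R,4S)-2-(3,5-diformyl-2,4,6-trimethoxyphenyl)-7-hydroxy-5-methoxy-4-(2-methylpropyl)-3-(propan-2-yl)-3,4-dihydro-2H-chromene-6,8-dicarbaldehyde
Conditions: Cl2CHOMe (12 eq), TiCl4 (12 eq), CH2Cl2, −78 → 0 °C; then H2O
Reagents that add atoms: dichloromethyl methyl ether, COC(Cl)Cl; water, O
Why: Rieche formylation takes the only four free arene positions, C6 and C8 of ring A (each ortho or para to three oxygens and directed by the titanium phenoxide at C7) and C3′ and C5′ of ring B, phloroglucinol ethers being electron-rich enough to accept two formyl groups per ring.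

**Step 13**
Reactants: 28 (2R,3R,4S)-2-(3,5-diformyl-2,4,6-trimethoxyphenyl)-7-hydroxy-5-methoxy-4-(2-methylpropyl)-3-(propan-2-yl)-3,4-dihydro-2H-chromene-6,8-dicarbaldehyde
Product: 29 sideroxylonal A
Conditions: BCl3 (excess), CH2Cl2, −78 → 0 °C; then H2O
Reagents that add atoms: none
Why: Chelation-assisted Lewis acid ether cleavage, in which BCl3 removes aryl methyl ethers that sit ortho to a formyl group (all four: C5, C2′, C4′, C6′), while ionisation of the benzylic C2–O1 bond is disfavoured by the now electron-poor diformyl aryl ring.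

**Compound list**
1 | 2,4,6-trimethoxybenzaldehyde | COc1cc(OC)c(C=O)c(OC)c1 | starting material
2 | methyl propiolate | C#CC(=O)OC | starting material
3 | methyl (R)-4-hydroxy-4-(2,4,6-trimethoxyphenyl)but-2-ynoate | COC(=O)C#C[C@@H](O)c1c(OC)cc(OC)cc1OC | intermediate
4 | methyl (R,Z)-4-hydroxy-4-(2,4,6-trimethoxyphenyl)but-2-enoate (not isolated) | COC(=O)/C=C\[C@@H](O)c1c(OC)cc(OC)cc1OC | intermediate
5 | (R)-5-(2,4,6-trimethoxyphenyl)furan-2(5H)-one | O=C1C=C[C@H](c2c(OC)cc(OC)cc2OC)O1 | intermediate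
6 | isopropylmagnesium chloride | CC(C)[Mg]Cl | starting material
7 | isobutyraldehyde | CC(C)C=O | starting material
8 | chloromagnesium enolate of the 4,5-trans 4-(propan-2-yl)-5-(2,4,6-trimethoxyphenyl)oxolan-2-one (5R, isopropyl anti to aryl; not isolated) | Cl[Mg]OC1=C[C@@H](C(C)C)[C@H](c2c(OC)cc(OC)cc2OC)O1 | intermediate
9 | (3S,4R,5R)-3-(1-hydroxy-2-methylpropyl)-4-(propan-2-yl)-5-(2,4,6-trimethoxyphenyl)oxolan-2-one, both carbinol epimers | CC(C)C(O)[C@H]1C(=O)O[C@@H](c2c(OC)cc(OC)cc2OC)[C@@H]1C(C)C | intermediate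
10 | methanesulfonate of 9 (not isolated) | CC(C)C(OS(C)(=O)=O)[C@H]1C(=O)O[C@@H](c2c(OC)cc(OC)cc2OC)[C@@H]1C(C)C | intermediate
11 | (4R,5R,E)-3-(2-methylpropylidene)-4-(propan-2-yl)-5-(2,4,6-trimethoxyphenyl)oxolan-2-one | CC(C)/C=C1/C(=O)O[C@@H](c2c(OC)cc(OC)cc2OC)[C@@H]1C(C)C | intermediate
12 | (3S,4R,5R)-3-(2-methylpropyl)-4-(propan-2-yl)-5-(2,4,6-trimethoxyphenyl)oxolan-2-one (3,4-cis, 4,5-trans) | CC(C)C[C@@H]1C(=O)O[C@@H](c2c(OC)cc(OC)cc2OC)[C@@H]1C(C)C | intermediate
13 | (3S,4R,5R)-3-(2-methylpropyl)-4-(propan-2-yl)-5-(2,4,6-trimethoxyphenyl)oxolan-2-ol, both anomers | CC(C)C[C@@H]1C(O)O[C@@H](c2c(OC)cc(OC)cc2OC)[C@@H]1C(C)C | intermediate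
14 | (1R,2R,3S)-3-ethynyl-5-methyl-2-(propan-2-yl)-1-(2,4,6-trimethoxyphenyl)hexan-1-ol | CC(C)C[C@H](C#C)[C@@H](C(C)C)[C@@H](O)c1c(OC)cc(OC)cc1OC | intermediate
15 | dilithium salt of 14 after acetylide oxidation: lithium ynolate and lithium alkoxide (not isolated) | CC(C)C[C@H](C#CO[Li])[C@@H](C(C)C)[C@@H](O[Li])c1c(OC)cc(OC)cc1OC | intermediate
16 | (1R,2R,3S)-5-methyl-2-(propan-2-yl)-3-({[tri(propan-2-yl)silyl]oxy}ethynyl)-1-(2,4,6-trimethoxyphenyl)hexan-1-ol | CC(C)C[C@H](C#CO[Si](C(C)C)(C(C)C)C(C)C)[C@@H](C(C)C)[C@@H](O)c1c(OC)cc(OC)cc1OC | intermediate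
17 | (E)-1,2-dichlorovinyl ether of 16 (not isolated) | CC(C)C[C@H](C#CO[Si](C(C)C)(C(C)C)C(C)C)[C@@H](C(C)C)[C@@H](O/C(Cl)=C\Cl)c1c(OC)cc(OC)cc1OC | intermediate
18 | lithium alkoxyacetylide from 17 (not isolated) | CC(C)C[C@H](C#CO[Si](C(C)C)(C(C)C)C(C)C)[C@@H](C(C)C)[C@@H](OC#C[Li])c1c(OC)cc(OC)cc1OC | intermediate
19 | (1R,2R,3S)-diyne: 16 with its hydroxyl converted into a [tri(propan-2-yl)silyl]ethynyl ether | CC(C)C[C@H](C#CO[Si](C(C)C)(C(C)C)C(C)C)[C@@H](C(C)C)[C@@H](OC#C[Si](C(C)C)(C(C)C)C(C)C)c1c(OC)cc(OC)cc1OC | intermediate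
20 | 2-substituted 3-{[tri(propan-2-yl)silyl]oxy}cyclobut-2-en-1-one carrying the C-silylated ethynyl ether (not isolated) | CC(C)C[C@H](C1=C(O[Si](C(C)C)(C(C)C)C(C)C)CC1=O)[C@@H](C(C)C)[C@@H](OC#C[Si](C(C)C)(C(C)C)C(C)C)c1c(OC)cc(OC)cc1OC | intermediate
21 | tetrabutylammonium 3-oxocyclobut-1-en-1-olate carrying the free ethynyl ether (not isolated) | CC(C)C[C@H](C1=C([O-])CC1=O)[C@@H](C(C)C)[C@@H](OC#C)c1c(OC)cc(OC)cc1OC.CCCC[N+](CCCC)(CCCC)CCCC | intermediate
22 | 2-[(1R,2R,3S)-1-(ethynyloxy)-5-methyl-2-(propan-2-yl)-1-(2,4,6-trimethoxyphenyl)hexan-3-yl]-3-methoxycyclobut-2-en-1-one | CC(C)C[C@H](C1=C(OC)CC1=O)[C@@H](C(C)C)[C@@H](OC#C)c1c(OC)cc(OC)cc1OC | intermediate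
23 | 3-methoxyvinylketene from ring opening of 22 (not isolated) | CC(C)C[C@H](C(=C=O)C(OC)=C)[C@@H](C(C)C)[C@@H](OC#C)c1c(OC)cc(OC)cc1OC | intermediate
24 | 6-(1-methoxyethenyl)-5-(2-methylpropyl)-4-(propan-2-yl)-3-(2,4,6-trimethoxyphenyl)-2-oxabicyclo[4.2.0]oct-1(8)-en-7-one, either configuration at C6 (not isolated) | CC(C)C[C@@H]1C2(C(OC)=C)C(=O)C=C2O[C@@H](c2c(OC)cc(OC)cc2OC)[C@@H]1C(C)C | intermediate
25 | 2-[5-(1-methoxyethenyl)-4-(2-methylpropyl)-3-(propan-2-yl)-2-(2,4,6-trimethoxyphenyl)-3,4-dihydro-2H-pyran-6-yl]ethen-1-one (dienylketene, not isolated) | CC(C)C[C@@H]1C(C(OC)=C)=C(C=C=O)O[C@@H](c2c(OC)cc(OC)cc2OC)[C@@H]1C(C)C | intermediate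
26 | keto tautomer of 27, 5-methoxy-2,3,4,6-tetrahydro-7H-chromen-7-one with the same C2, C3, C4 substituents (not isolated) | CC(C)C[C@@H]1C2=C(OC)CC(=O)C=C2O[C@@H](c3c(OC)cc(OC)cc3OC)[C@@H]1C(C)C | intermediate
27 | (2R,3R,4S)-5-methoxy-4-(2-methylpropyl)-3-(propan-2-yl)-2-(2,4,6-trimethoxyphenyl)-3,4-dihydro-2H-chromen-7-ol | CC(C)C[C@@H]1c2c(OC)cc(O)cc2O[C@@H](c2c(OC)cc(OC)cc2OC)[C@@H]1C(C)C | intermediate
28 | (2R,3R,4S)-2-(3,5-diformyl-2,4,6-trimethoxyphenyl)-7-hydroxy-5-methoxy-4-(2-methylpropyl)-3-(propan-2-yl)-3,4-dihydro-2H-chromene-6,8-dicarbaldehyde | CC(C)C[C@@H]1c2c(OC)c(C=O)c(O)c(C=O)c2O[C@@H](c2c(OC)c(C=O)c(OC)c(C=O)c2OC)[C@@H]1C(C)C | intermediate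
29 | sideroxylonal A, (2R,3R,4S) | CC(C)C[C@@H]1c2c(O)c(C=O)c(O)c(C=O)c2O[C@@H](c2c(O)c(C=O)c(O)c(C=O)c2O)[C@@H]1C(C)C | target

**Step count and risks**

Total step count: 13. Longest linear sequence: 13 steps (1 to 29, fully linear).

Steps most likely to fail:

1. Step 11 (Proposed new method). The vinylketene may reclose to the cyclobutenone faster than the tethered ynol ether captures it, because the bicyclo[4.2.0] transition state is demanding. The benzylic ethynyl ether may also be lost first, by retro-ene release of ketene or by ionisation of the C2–O bond. The fallback uses known chemistry and sets out from 16. Silylation of the carbinol (Et3SiCl, imidazole) gives the triethylsilyl ether F1, and ketene cycloaddition to its siloxyalkyne gives the 3-siloxycyclobutenone F2. Thermal intermolecular Danheiser benzannulation of F2 with methoxyacetylene (toluene, 80 °C, sealed tube) gives the phenol F3, in which ynol ether polarity places the side chain between the methoxy and the silyloxy group. Bu4NF removes both silyl groups to give the triol F4. Acid (PPTS, CH2Cl2) ionises the trimethoxybenzylic carbinol, the ortho phenol closes the pyran ring under thermodynamic control (2,3-trans), and the route is rejoined at 27.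

2. Step 10. Ketene may also add to the capped ynol ether if steric discrimination is insufficient. The cyclobutenolate may be methylated on carbon or decompose, or the liberated ethynyl ether may be lost during the unmasking. The fallback avoids ketene and the masked ynol ether altogether, gives up the tether, and sets out from 16. Heating 16 with commercial 3-ethoxycyclobut-2-en-1-one (toluene, 100 °C) uses the siloxyalkyne of 16 as the ketenophile in an intermolecular Danheiser benzannulation and gives the phenol F5, with the side chain between the new hydroxyl and the silyloxy group and the ethoxy group para to it. PPTS closes the pyran ring through the new phenol onto the benzylic carbinol to give the chroman F6, and Bu4NF gives the C5 phenol F7. Fourfold formylation (Cl2CHOMe, TiCl4) gives the tetraaldehyde F8, and BBr3 cleaves the ethyl ether and the three methyl ethers, returning to the route at 29.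

3. Step 9. Addition of the hindered, ionisation-prone benzylic alkoxide to dichloroacetylene may be incomplete, or n-BuLi may attack silicon of the siloxyalkyne before the chlorine–lithium exchange is finished. The fallback builds the ynol ether by formate olefination and sets out from 16. Formylation (formic acetic anhydride, pyridine, 0 °C) gives the formate F9, and dibromo-olefination of the formate carbonyl (PPh3, CBr4, Zn, CH2Cl2) gives the 2,2-dibromovinyl ether F10. Treatment with n-BuLi (2.2 eq, −78 °C) and then i-Pr3SiOTf gives the C-silylated ynol ether and rejoins the route at 19.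

**Further compounds**
F1 | step 11 | O-triethylsilyl ether of 16 | CC(C)C[C@H](C#CO[Si](C(C)C)(C(C)C)C(C)C)[C@@H](C(C)C)[C@@H](O[Si](CC)(CC)CC)c1c(OC)cc(OC)cc1OC
F2 | step 11 | 2-substituted 3-{[tri(propan-2-yl)silyl]oxy}cyclobut-2-en-1-one with the O-triethylsilyl carbinol | CC(C)C[C@H](C1=C(O[Si](C(C)C)(C(C)C)C(C)C)CC1=O)[C@@H](C(C)C)[C@@H](O[Si](CC)(CC)CC)c1c(OC)cc(OC)cc1OC
F3 | step 11 | 3-methoxy-5-{[tri(propan-2-yl)silyl]oxy}phenol carrying the (1R,2R,3S) side chain of F1 at C4 | CC(C)C[C@H](c1c(OC)cc(O)cc1O[Si](C(C)C)(C(C)C)C(C)C)[C@@H](C(C)C)[C@@H](O[Si](CC)(CC)CC)c1c(OC)cc(OC)cc1OC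
F4 | step 11 | 4-[(1R,2R,3S)-1-hydroxy-5-methyl-2-(propan-2-yl)-1-(2,4,6-trimethoxyphenyl)hexan-3-yl]-5-methoxybenzene-1,3-diol | CC(C)C[C@H](c1c(OC)cc(O)cc1O)[C@@H](C(C)C)[C@@H](O)c1c(OC)cc(OC)cc1OC
F5 | step 10 | 5-ethoxy-2-[(1R,2R,3S)-1-hydroxy-5-methyl-2-(propan-2-yl)-1-(2,4,6-trimethoxyphenyl)hexan-3-yl]-3-{[tri(propan-2-yl)silyl]oxy}phenol | CC(C)C[C@H](c1c(O)cc(OCC)cc1O[Si](C(C)C)(C(C)C)C(C)C)[C@@H](C(C)C)[C@@H](O)c1c(OC)cc(OC)cc1OC
F6 | step 10 | (2R,3R,4S)-7-ethoxy-4-(2-methylpropyl)-3-(propan-2-yl)-5-{[tri(propan-2-yl)silyl]oxy}-2-(2,4,6-trimethoxyphenyl)-3,4-dihydro-2H-chromene | CC(C)C[C@@H]1c2c(O[Si](C(C)C)(C(C)C)C(C)C)cc(OCC)cc2O[C@@H](c2c(OC)cc(OC)cc2OC)[C@@H]1C(C)C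
F7 | step 10 | (2R,3R,4S)-7-ethoxy-4-(2-methylpropyl)-3-(propan-2-yl)-2-(2,4,6-trimethoxyphenyl)-3,4-dihydro-2H-chromen-5-ol | CC(C)C[C@@H]1c2c(O)cc(OCC)cc2O[C@@H](c2c(OC)cc(OC)cc2OC)[C@@H]1C(C)C
F8 | step 10 | (2R,3R,4S)-2-(3,5-diformyl-2,4,6-trimethoxyphenyl)-7-ethoxy-5-hydroxy-4-(2-methylpropyl)-3-(propan-2-yl)-3,4-dihydro-2H-chromene-6,8-dicarbaldehyde | CC(C)C[C@@H]1c2c(O)c(C=O)c(OCC)c(C=O)c2O[C@@H](c2c(OC)c(C=O)c(OC)c(C=O)c2OC)[C@@H]1C(C)C
F9 | step 9 | formate ester of 16 | CC(C)C[C@H](C#CO[Si](C(C)C)(C(C)C)C(C)C)[C@@H](C(C)C)[C@@H](OC=O)c1c(OC)cc(OC)cc1OC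
F10 | step 9 | 2,2-dibromovinyl ether of 16 | CC(C)C[C@H](C#CO[Si](C(C)C)(C(C)C)C(C)C)[C@@H](C(C)C)[C@@H](OC=C(Br)Br)c1c(OC)cc(OC)cc1OC
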